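(The numbers in the tables come from a simulation for substances that don't exist; the scatter is artificial.)

Reading this flask at any time up to 15 d means asking how much target stands in it then, and these runs are what I have:

| flask | starting material | protic impurity | remark | time |
|---|---|---|---|---|
| summer | 15 mM | 2.2 mM | run made earlier |  |
| noon | 24 mM | 2.2 mM | run made earlier |  |
| flask | 11 mM | 2.20 mM |  | 15 d |

- summer (time / d: target / %): 0.167: 60.9; 0.417: 57.3; 1.04: 44.4; 3.00: 24.7; 8.00: 11.1; 20.0: 10.5
- noon (time / d: target / %): 0.167: 60.0; 0.417: 57.0; 1.04: 45.4; 3.00: 27.6; 8.00: 12.1; 20.0: 8.6

(readings scatter by 1 percentage point)

- when, up to 15 d, the flask holds most target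
- the amount of target, in percent of the starting material charged, at that time
- the first time at which target reaches 42 %, in the same percent, in d

- candidate steps: target -> over-reaction product; target <-> isomer of the product A; starting material <-> target; target <-> isomer of the product B; starting material <-> isomer of the product A; starting material + protic impurity -> quenched substrate

Two numbers seem to quarrel: the impurity can take 14.7 % of the charge in the summer run and 9.17 % in the noon run, yet at 0.167 d they read 60.9 % and 60.0 % of target. In the new flask the impurity charge over the starting material charge gives 20.0 %, which I call the quench ceiling. By the candidate step each impurity used makes one quenched substrate, so integrating that rate gives quenched substrate as the ceiling times the fraction of impurity used, whatever the path. The ceiling tells where the quench ends, not how fast it begins: at the very start the quench takes starting material at a fractional rate proportional to the impurity charge, and that charge is equal in the two runs, so unequal ceilings need not part the early readings, although this rate falls as the impurity is used and the equality holds for the start alone. The new flask has the same impurity charge, so I expect it to begin like them.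

The forecast gives 60.5 % at 0.15 d and the asked level first at 0.05 d, holding that “the peak lies just before or near the first reading”.

The flask gives 60.6 % at 0.212 d, later than forecast, and reaches the asked level at 0.0562 d.

    target → over-reaction product (k = 4.52 × 10⁻⁸ s⁻¹)
    target ⇌ isomer of the product A (k = 3.07 × 10⁻⁵ s⁻¹)
    starting material ⇌ target (K = 9.60, k = 1.42 × 10⁻⁴ s⁻¹)
    target ⇌ isomer of the product B (K = 7.40, k = 5.88 × 10⁻⁶ s⁻¹)
    starting material ⇌ isomer of the product A (K = 2.60, k = 4.94 × 10⁻⁵ s⁻¹)
    starting material + protic impurity → quenched substrate (k = 0.00987 M⁻¹ s⁻¹)

At 15.0 d the flask keeps 5.3 % of its impurity, so the ceiling reckons 18.9 % of quenched substrate, and the flask holds 18.9 %. The neighbouring flask with 5.5 mM of impurity has a ceiling of 50.0 %. With 12.2 % of its impurity left at 15.0 d, the same reckoning gives 43.9 %, and that neighbouring flask holds 43.9 % of quenched substrate, its target having peaked at 53.8 %.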